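Retrosynthesis (drimane numbering): the hydroquinone goes back by redox and O-methylation to a 2,3,5-trimethoxyphenyl ring, the C5–H/C6–H pair to a C5=C6 alkene, and C11–Cl to a C11 aryl ketone by way of its enol triflate.
Enabling feature: in that ketone the chain C11(=O)–C9–C10–C5=C6, laid along ring B, is a gamma,delta-unsaturated ketone and hence a Claisen retron. Cutting C9–C10 and tying the C11 oxygen to C6 turns carbocyclic ring B into a 6-aryl-3,4-dihydro-2H-pyran that carries ring A as a 2,6,6-trimethylcyclohexenyl group on the carbinol carbon C6.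
Further cuts: aryl–C11 (Negishi coupling of a lactone-derived ketene acetal phosphate) and C5–C6 (Shapiro vinyllithium plus (R)-4-methyl-delta-valerolactone).
Forward order: ring A is bought, the chain C6–C7–C8–C9–C11 is attached, the O-heterocycle closes as a delta-lactone, the arene is coupled on and ring B closes in the [3,3] shift. C11–Cl, the C5–C6 hydrogenation and the release of the hydroquinone follow.
Stereochemistry: C8 comes from enzymatic desymmetrisation of a prochiral diester, C6 from a CBS reduction, C10 (and the transient C9) by transfer from C6 in the Claisen step, C5 from a radical hydrogenation to the trans-decalin, and the E-chloroalkene from chloride attack on the open C8 flank of a linear vinyl cation.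

Key step: step 11

Remark: all intermediates carry drimane numbers (C1–C10 decalin carbons, C11 the aryl-bearing carbon), alpha and beta refer to the usual drawing with the C10 methyl beta, and the target alkene is read as E, with Cl on the C8 side and the arene on the C10 side.

Step 1
Reactants: 1 dimethyl 3-methylglutarate
Product: 2 (R)-5-methoxy-3-methyl-5-oxopentanoic acid
Conditions: pig liver esterase, pH 7 phosphate buffer–MeOH (4:1), −10 °C
Reagents that add atoms: water, O
Why: Enzymatic desymmetrisation by enantiotopic-group-selective ester hydrolysis is established for this prochiral diester and should give the (R)-half-ester, which sets the future C8 and marks the acid end as C11 and the ester end as C6.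

Step 2
Reactants: 2 (R)-5-methoxy-3-methyl-5-oxopentanoic acid
Product: 4 (R)-4-methyltetrahydro-2H-pyran-2-one, via hydroxy ester 3 (not isolated)
Conditions: BH3·SMe2, THF, 0 °C to rt; then cat. TsOH, CH2Cl2, rt
Reagents that add atoms: none
Why: Chemoselective borane reduction of a carboxylic acid beside an ester, followed by acid-catalysed lactonisation of hydroxy ester 3, is standard, and the C8 centre, beta to both termini, cannot epimerise.

Step 3
Reactants: 5 2,2,6-trimethylcyclohexanone (racemic)
Product: 6 N'-[(E)-2,2,6-trimethylcyclohexylidene]-2,4,6-triisopropylbenzenesulfonohydrazide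
Conditions: 2,4,6-triisopropylbenzenesulfonyl hydrazide, cat. HCl, MeCN, rt
Reagents that add atoms: 2,4,6-triisopropylbenzenesulfonyl hydrazide, NNS(=O)(=O)c1c(C(C)C)cc(C(C)C)cc1C(C)C
Why: Acid-catalysed sulfonylhydrazone formation should place the N–N bond anti to the quaternary carbon, on the side of the only alpha-hydrogen that the next step has to remove, and the stereocentre of racemic 5 disappears there.

Step 4
Reactants: 6 N'-[(E)-2,2,6-trimethylcyclohexylidene]-2,4,6-triisopropylbenzenesulfonohydrazide; 4 (R)-4-methyltetrahydro-2H-pyran-2-one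
Product: 8 (R)-5-hydroxy-3-methyl-1-(2,6,6-trimethylcyclohex-1-en-1-yl)pentan-1-one, via vinyllithium 7 (not isolated)
Conditions: 6, n-BuLi (2.1 equiv), TMEDA, THF, −78 to 0 °C; then 4, −78 °C
Reagents that add atoms: none
Why: In this Shapiro reaction, double deprotonation and loss of sulfinate and N2 give vinyllithium 7, whose acyl substitution on lactone 4 forms C5–C6 and stops at the ketone because the new carbonyl is shielded by the 2,6,6-trimethylcyclohexenyl group.

Step 5
Reactants: 8 (R)-5-hydroxy-3-methyl-1-(2,6,6-trimethylcyclohex-1-en-1-yl)pentan-1-one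
Product: 9 (1S,3R)-3-methyl-1-(2,6,6-trimethylcyclohex-1-en-1-yl)pentane-1,5-diol
Conditions: (R)-2-methyl-CBS-oxazaborolidine (0.2 equiv), BH3·SMe2, THF, −20 °C
Reagents that add atoms: none
Why: In this Corey–Bakshi–Shibata reduction the (R)-oxazaborolidine–borane complex binds the carbonyl lone pair remote from the very large cyclohexenyl group and delivers hydride to the Re face, which sets (S)-C6 under reagent control irrespective of the distant C8 centre.

Step 6
Reactants: 9 (1S,3R)-3-methyl-1-(2,6,6-trimethylcyclohex-1-en-1-yl)pentane-1,5-diol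
Product: 11 (4S,6S)-4-methyl-6-(2,6,6-trimethylcyclohex-1-en-1-yl)tetrahydro-2H-pyran-2-one (cis), via lactol 10 (not isolated)
Conditions: TEMPO (0.2 equiv), PhI(OAc)2 (2.5 equiv), CH2Cl2, rt
Reagents that add atoms: none
Why: In this oxoammonium-mediated oxidative lactonisation of a 1,5-diol the unhindered primary alcohol is oxidised first, the aldehyde closes to lactol 10 on the hindered allylic hydroxyl and a second oxidation gives the cis-lactone without touching C6 or C8, while any trans-isomer left by imperfect selectivity in steps 1 and 5 can be removed here by chromatography.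

Step 7
Reactants: 12 5-bromovanillin
Product: 14 2-bromo-6-methoxybenzene-1,4-diol, via aryl formate 13 (not isolated)
Conditions: 30% aq. H2O2, NaOH, H2O–THF, 0 °C to rt; then 1 M HCl
Reagents that add atoms: hydrogen peroxide, OO
Why: In this Dakin oxidation hydroperoxide adds to the aldehyde of the para-hydroxybenzaldehyde, aryl migration gives formate 13 and base hydrolysis frees the hydroquinone.

Step 8
Reactants: 14 2-bromo-6-methoxybenzene-1,4-diol
Product: 15 1-bromo-2,3,5-trimethoxybenzene
Conditions: MeI, K2CO3, acetone, reflux, N2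
Reagents that add atoms: iodomethane, CI
Why: Williamson ether synthesis on both phenols gives the robust trimethyl ether, whose 2- and 5-methoxy groups are para to each other and can later be removed oxidatively.

Step 9
Reactants: 11 (4S,6S)-4-methyl-6-(2,6,6-trimethylcyclohex-1-en-1-yl)tetrahydro-2H-pyran-2-one
Product: 17 diphenyl (2S,4S)-4-methyl-2-(2,6,6-trimethylcyclohex-1-en-1-yl)-3,4-dihydro-2H-pyran-6-yl phosphate, via lactone enolate 16 (not isolated)
Conditions: KN(SiMe3)2, THF–DMPU, −78 °C; then (PhO)2P(O)Cl
Reagents that add atoms: diphenyl chlorophosphate, O=P(Cl)(Oc1ccccc1)Oc1ccccc1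
Why: Kinetic enolisation at C9, the only alpha-position, and O-phosphorylation of enolate 16 is the standard entry to lactone-derived ketene acetal phosphates, and the basic medium spares the ionisable allylic C6–O bond and C8.

Step 10
Reactants: 15 1-bromo-2,3,5-trimethoxybenzene; 17 diphenyl (2S,4S)-4-methyl-2-(2,6,6-trimethylcyclohex-1-en-1-yl)-3,4-dihydro-2H-pyran-6-yl phosphate
Product: 20 (2S,4S)-4-methyl-6-(2,3,5-trimethoxyphenyl)-2-(2,6,6-trimethylcyclohex-1-en-1-yl)-3,4-dihydro-2H-pyran (cis), via aryllithium 18 (not isolated), via arylzinc chloride 19 (not isolated)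
Conditions: 15, n-BuLi, THF, −78 °C; ZnCl2, −78 °C to rt; then 17, Pd(PPh3)4 (5 mol %), THF, 50 °C
Reagents that add atoms: none
Why: In this Negishi coupling bromine–lithium exchange and transmetalation give arylzinc 19, and zerovalent palladium inserts into the C11–O(phosphate) bond of 17, so that the aryl–C11 bond forms under neutral, anhydrous conditions that spare the acid-labile aryl enol ether and both stereocentres.

Step 11
Reactants: 20 (2S,4S)-4-methyl-6-(2,3,5-trimethoxyphenyl)-2-(2,6,6-trimethylcyclohex-1-en-1-yl)-3,4-dihydro-2H-pyran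
Product: 21 [(1R,2S,8aR)-2,5,5,8a-tetramethyl-1,2,3,5,6,7,8,8a-octahydronaphthalen-1-yl](2,3,5-trimethoxyphenyl)methanone (5-ene, 8-beta methyl, 9-alpha aroyl, 10-beta methyl)
Conditions: 1,2-dichlorobenzene (degassed, 0.02 M), 2,6-di-tert-butylpyridine (0.2 equiv), BHT (cat.), silylated sealed tube, 200 °C
Reagents that add atoms: none
Why: Proposed new method: the enol ether C9=C11–O and the allyl unit C6–C5=C10 of 20 make up an allyl vinyl ether locked inside the pyran, so heating should start a concerted suprafacial [3,3] shift through the only reachable, boat-like and bicyclo[2.2.2]octane-shaped transition state, in which C9–C10 forms while C6–O breaks and the C11 aryl ketone is released. The closest known reaction type is the thermal Claisen ring contraction of 2-vinyl- and 2-propenyl-3,4-dihydro-2H-pyrans to cyclohex-3-enyl carbonyl compounds, and the new element is a fully substituted ring alkene as the terminus that has to become a quaternary carbon. Ring B (C5 to C10) closes by this pericyclic ring contraction, a six-membered O-heterocycle being exchanged for a six-membered carbocycle, so that no exo or endo mode applies. C10 is controlled by chirality transfer from C6, because C9 must arrive on the allyl face from which oxygen leaves and the forming ring allows only the C5=C6 geometry with C7 cis to C10, which turns the C10 methyl beta; C9 is controlled by the tether, because C10 can reach only the pyran face that bears the cyclohexenyl group, which leaves the aroyl group alpha and trans to the spectator 8-beta methyl. The step needs periselectivity over retro-hetero-Diels–Alder cleavage and over heterolysis of the allylic C6–O bond with proton loss, and the gain of a conjugated aryl ketone, the donor arene on C11, the apolar medium and the strict exclusion of acid are meant to secure it.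

Step 12
Reactants: 21 [(1R,2S,8aR)-2,5,5,8a-tetramethyl-1,2,3,5,6,7,8,8a-octahydronaphthalen-1-yl](2,3,5-trimethoxyphenyl)methanone
Product: 23 (Z)-[(2S,8aS)-2,5,5,8a-tetramethyl-3,5,6,7,8,8a-hexahydronaphthalen-1(2H)-ylidene](2,3,5-trimethoxyphenyl)methyl trifluoromethanesulfonate, via potassium enolate 22 (not isolated)
Conditions: KN(SiMe3)2 (1.5 equiv), THF, −78 to 0 °C; then PhNTf2, −78 °C to rt; filtration through basic alumina
Reagents that add atoms: N-phenylbis(trifluoromethanesulfonimide), O=S(=O)(N(c1ccccc1)S(=O)(=O)C(F)(F)F)C(F)(F)F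
Why: This enolate O-sulfonylation can be forced because C9–H is the only acidic hydrogen of 21 and lies axial on the open beta face in the ring B half-chair that places the aroyl and C8 methyl groups equatorial; the transient C9 centre is erased, and the geometry of 23 (Z expected, arene next to the smaller C8) has no bearing on the next step.

Step 13
Reactants: 23 (Z)-[(2S,8aS)-2,5,5,8a-tetramethyl-3,5,6,7,8,8a-hexahydronaphthalen-1(2H)-ylidene](2,3,5-trimethoxyphenyl)methyl trifluoromethanesulfonate
Product: 25 1-{(E)-chloro[(2S,8aS)-2,5,5,8a-tetramethyl-3,5,6,7,8,8a-hexahydronaphthalen-1(2H)-ylidene]methyl}-2,3,5-trimethoxybenzene, via vinyl cation 24 (not isolated)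
Conditions: n-Bu4NCl (5 equiv), 2,6-di-tert-butylpyridine (0.2 equiv), MeCN, 60 °C
Reagents that add atoms: tetrabutylammonium chloride, CCCC[N+](CCCC)(CCCC)CCCC.[Cl-]
Why: In this vinylic SN1 substitution the triflate ionises to the linear alpha-aryl vinyl cation 24, stabilised by the ortho-methoxy-substituted ring that is already twisted into overlap with the developing in-plane orbital, and chloride enters in the C8–C9–C10 plane from the C8 flank, where only an equatorial hydrogen lies, rather than from the C10 flank blocked by C1H2, which should give the E-alkene with Cl cis to C8.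

Step 14
Reactants: 25 1-{(E)-chloro[(2S,8aS)-2,5,5,8a-tetramethyl-3,5,6,7,8,8a-hexahydronaphthalen-1(2H)-ylidene]methyl}-2,3,5-trimethoxybenzene
Product: 27 1-{(E)-chloro[(2S,4aS,8aS)-2,5,5,8a-tetramethyloctahydronaphthalen-1(2H)-ylidene]methyl}-2,3,5-trimethoxybenzene, via C5 radical 26 (not isolated)
Conditions: Mn(dpm)3 (10 mol %, dpm = 2,2,6,6-tetramethylheptane-3,5-dionate), PhSiH3, t-BuOOH, i-PrOH, rt
Reagents that add atoms: none
Why: In this radical hydrogenation by metal-hydride hydrogen-atom transfer H adds to the accessible C6 and the tertiary radical 26 takes up the second H on its alpha face, anti to the C10 and C4-beta methyl groups, to give the trans-decalin with (S)-C5, the favoured fusion now that C9 is sp2 and allylic strain with Cl holds the C8 methyl axial, while the tetrasubstituted, twisted chloroalkene next to quaternary C10 should be too hindered to accept H.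

Step 15
Reactants: 27 1-{(E)-chloro[(2S,4aS,8aS)-2,5,5,8a-tetramethyloctahydronaphthalen-1(2H)-ylidene]methyl}-2,3,5-trimethoxybenzene
Product: 28 2-{(E)-chloro[(2S,4aS,8aS)-2,5,5,8a-tetramethyloctahydronaphthalen-1(2H)-ylidene]methyl}-6-methoxycyclohexa-2,5-diene-1,4-dione
Conditions: (NH4)2Ce(NO3)6 (2.5 equiv), MeCN–H2O, 0 °C
Reagents that add atoms: water, O
Why: Oxidative demethylation of a para-dimethoxyarene by tetravalent cerium gives the methoxy-para-quinone, since the 3-methoxy group has no para partner and the hindered, electron-poor chloroalkene should be inert.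

Step 16
Reactants: 28 2-{(E)-chloro[(2S,4aS,8aS)-2,5,5,8a-tetramethyloctahydronaphthalen-1(2H)-ylidene]methyl}-6-methoxycyclohexa-2,5-diene-1,4-dione
Product: 29 2-{(E)-chloro[(2S,4aS,8aS)-2,5,5,8a-tetramethyloctahydronaphthalen-1(2H)-ylidene]methyl}-6-methoxybenzene-1,4-diol (CNP0162917.1)
Conditions: Na2S2O4, THF–H2O, rt
Reagents that add atoms: none
Why: Dithionite reduction of a quinone to its hydroquinone is mild and near neutral and leaves the chloroalkene geometry and all stereocentres untouched.

Compound list
1 | dimethyl 3-methylglutarate | COC(=O)CC(C)CC(=O)OC | starting material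
2 | (R)-5-methoxy-3-methyl-5-oxopentanoic acid | OC(=O)C[C@@H](C)CC(=O)OC | intermediate
3 | methyl (R)-5-hydroxy-3-methylpentanoate | OCC[C@@H](C)CC(=O)OC | intermediate
4 | (R)-4-methyltetrahydro-2H-pyran-2-one | O=C1C[C@H](C)CCO1 | intermediate
5 | 2,2,6-trimethylcyclohexanone (racemic) | CC1CCCC(C)(C)C1=O | starting material
6 | N'-[(E)-2,2,6-trimethylcyclohexylidene]-2,4,6-triisopropylbenzenesulfonohydrazide | CC1CCCC(C)(C)/C1=N/NS(=O)(=O)c2c(C(C)C)cc(C(C)C)cc2C(C)C | intermediate
7 | (2,6,6-trimethylcyclohex-1-en-1-yl)lithium | [Li]C1=C(C)CCCC1(C)C | intermediate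
8 | (R)-5-hydroxy-3-methyl-1-(2,6,6-trimethylcyclohex-1-en-1-yl)pentan-1-one | OCC[C@@H](C)CC(=O)C1=C(C)CCCC1(C)C | intermediate
9 | (1S,3R)-3-methyl-1-(2,6,6-trimethylcyclohex-1-en-1-yl)pentane-1,5-diol | OCC[C@@H](C)C[C@H](O)C1=C(C)CCCC1(C)C | intermediate
10 | (4S,6S)-4-methyl-6-(2,6,6-trimethylcyclohex-1-en-1-yl)tetrahydro-2H-pyran-2-ol (anomers) | OC1C[C@@H](C)C[C@H](O1)C2=C(C)CCCC2(C)C | intermediate
11 | (4S,6S)-4-methyl-6-(2,6,6-trimethylcyclohex-1-en-1-yl)tetrahydro-2H-pyran-2-one (cis) | O=C1C[C@@H](C)C[C@H](O1)C2=C(C)CCCC2(C)C | intermediate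
12 | 5-bromovanillin | COc1cc(C=O)cc(Br)c1O | starting material
13 | 3-bromo-4-hydroxy-5-methoxyphenyl formate | COc1cc(OC=O)cc(Br)c1O | intermediate
14 | 2-bromo-6-methoxybenzene-1,4-diol | COc1cc(O)cc(Br)c1O | intermediate
15 | 1-bromo-2,3,5-trimethoxybenzene | COc1cc(OC)cc(Br)c1OC | intermediate
16 | potassium (2S,4S)-4-methyl-2-(2,6,6-trimethylcyclohex-1-en-1-yl)-3,4-dihydro-2H-pyran-6-olate | [K+].[O-]C1=C[C@@H](C)C[C@H](O1)C2=C(C)CCCC2(C)C | intermediate
17 | diphenyl (2S,4S)-4-methyl-2-(2,6,6-trimethylcyclohex-1-en-1-yl)-3,4-dihydro-2H-pyran-6-yl phosphate | O=P(Oc1ccccc1)(Oc2ccccc2)OC3=C[C@@H](C)C[C@H](O3)C4=C(C)CCCC4(C)C | intermediate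
18 | (2,3,5-trimethoxyphenyl)lithium | [Li]c1cc(OC)cc(OC)c1OC | intermediate
19 | chloro(2,3,5-trimethoxyphenyl)zinc | Cl[Zn]c1cc(OC)cc(OC)c1OC | intermediate
20 | (2S,4S)-4-methyl-6-(2,3,5-trimethoxyphenyl)-2-(2,6,6-trimethylcyclohex-1-en-1-yl)-3,4-dihydro-2H-pyran (cis) | COc1cc(OC)cc(C2=C[C@@H](C)C[C@H](O2)C3=C(C)CCCC3(C)C)c1OC | intermediate
21 | [(1R,2S,8aR)-2,5,5,8a-tetramethyl-1,2,3,5,6,7,8,8a-octahydronaphthalen-1-yl](2,3,5-trimethoxyphenyl)methanone | COc1cc(OC)cc(C(=O)[C@@H]2[C@@H](C)CC=C3C(C)(C)CCC[C@]23C)c1OC | intermediate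
22 | potassium (Z)-enolate of 21 | COc1cc(OC)cc(/C([O-])=C2\[C@@H](C)CC=C3C(C)(C)CCC[C@]23C)c1OC.[K+] | intermediate
23 | (Z)-[(2S,8aS)-2,5,5,8a-tetramethyl-3,5,6,7,8,8a-hexahydronaphthalen-1(2H)-ylidene](2,3,5-trimethoxyphenyl)methyl trifluoromethanesulfonate | COc1cc(OC)cc(/C(OS(=O)(=O)C(F)(F)F)=C2\[C@@H](C)CC=C3C(C)(C)CCC[C@]23C)c1OC | intermediate
24 | alpha-(2,3,5-trimethoxyphenyl)vinyl cation at C11 | COc1cc(OC)cc([C+]=C2[C@@H](C)CC=C3C(C)(C)CCC[C@]23C)c1OC | intermediate
25 | 1-{(E)-chloro[(2S,8aS)-2,5,5,8a-tetramethyl-3,5,6,7,8,8a-hexahydronaphthalen-1(2H)-ylidene]methyl}-2,3,5-trimethoxybenzene | COc1cc(OC)cc(/C(Cl)=C2/[C@@H](C)CC=C3C(C)(C)CCC[C@]23C)c1OC | intermediate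
26 | tertiary C5 radical from H addition to C6 of 25 | COc1cc(OC)cc(/C(Cl)=C2/[C@@H](C)CC[C]3C(C)(C)CCC[C@]23C)c1OC | intermediate
27 | 1-{(E)-chloro[(2S,4aS,8aS)-2,5,5,8a-tetramethyloctahydronaphthalen-1(2H)-ylidene]methyl}-2,3,5-trimethoxybenzene | COc1cc(OC)cc(/C(Cl)=C2/[C@@H](C)CC[C@H]3C(C)(C)CCC[C@]23C)c1OC | intermediate
28 | 2-{(E)-chloro[(2S,4aS,8aS)-2,5,5,8a-tetramethyloctahydronaphthalen-1(2H)-ylidene]methyl}-6-methoxycyclohexa-2,5-diene-1,4-dione | COC1=CC(=O)C=C(/C(Cl)=C2/[C@@H](C)CC[C@H]3C(C)(C)CCC[C@]23C)C1=O | intermediate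
29 | 2-{(E)-chloro[(2S,4aS,8aS)-2,5,5,8a-tetramethyloctahydronaphthalen-1(2H)-ylidene]methyl}-6-methoxybenzene-1,4-diol (CNP0162917.1) | COc1cc(O)cc(/C(Cl)=C2/[C@@H](C)CC[C@H]3C(C)(C)CCC[C@]23C)c1O | target

Total step count: 16.
Longest linear sequence: 13 steps (1, 2, 4, 5, 6, 9, 10, 11, 12, 13, 14, 15, 16).

Steps most likely to fail

Step 11 (proposed new method). The contact between the C8 and C10 methyl groups in the boat may raise the barrier so far that retro-hetero-Diels–Alder fragmentation, or heterolysis of the allylic C6–O bond followed by proton loss, overtakes the [3,3] shift. The fallback uses known chemistry, the Ireland–Claisen ring contraction of an alkenyl lactone. It exchanges the same C9–C10 and C6–O bonds at a much lower temperature and brings in the arene afterwards.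
- It sets out from lactone 11, which is enolised with KN(SiMe3)2 and trapped with TBSCl to give the silyl ketene acetal F1.
- Heating in toluene at about 110 °C should give the ring-contracted silyl ester F2, and mild aqueous K2CO3 hydrolysis followed by acidification the carboxylic acid F3.
- (COCl)2 and catalytic DMF give the acid chloride F4.
- Negishi acylation of F4 by arylzinc chloride 19 under Pd(PPh3)4 catalysis comes back to the route at ketone 21.

Step 14. Hydrogen-atom transfer to the chlorostyrene unit may compete, or the second hydrogen may be delivered to the beta face of the C5 radical and erode the trans ring fusion. The fallback replaces the radical process by a hydroxyl-directed homogeneous hydrogenation carried out before chlorine is installed.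
- It sets out from ketone 21, which LiAlH4 in THF reduces to the benzylic carbinol F5; its side chain stands on the alpha face at C9.
- [Ir(cod)(PCy3)(py)]PF6 under H2 in CH2Cl2 binds this hydroxyl and should add H2 to the alpha face of C5=C6, giving the trans-fused carbinol F6.
- Dess–Martin oxidation then gives the saturated ketone F7, and KN(SiMe3)2 followed by PhNTf2 the saturated enol triflate F8.
- n-Bu4NCl in MeCN, as in step 13, comes back to the route at 27.

Step 12. Deprotonation of the shielded C9–H may be slow or incomplete, so that the base consumes the sulfonylating agent, or the labile triflate may ionise during isolation. The fallback avoids the enolate altogether by deoxychlorination. It sets out from ketone 21, which is treated in CH2Cl2 with Et3N and the adduct (PhO)3PCl2, prepared from P(OPh)3 and Cl2 at −30 °C. Activation of the carbonyl oxygen as an oxyphosphonium ion, chloride transfer to C11 and loss of H9 should lead directly to chloroalkene 25, where the route is rejoined; no new isolable compound is made.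

Further compounds
F1 | step 11 | (2S,4S)-6-(tert-butyldimethylsilyloxy)-4-methyl-2-(2,6,6-trimethylcyclohex-1-en-1-yl)-3,4-dihydro-2H-pyran | CC(C)(C)[Si](C)(C)OC1=C[C@@H](C)C[C@H](O1)C2=C(C)CCCC2(C)C
F2 | step 11 | tert-butyldimethylsilyl (1R,2S,8aR)-2,5,5,8a-tetramethyl-1,2,3,5,6,7,8,8a-octahydronaphthalene-1-carboxylate | CC(C)(C)[Si](C)(C)OC(=O)[C@@H]1[C@@H](C)CC=C2C(C)(C)CCC[C@]12C
F3 | step 11 | (1R,2S,8aR)-2,5,5,8a-tetramethyl-1,2,3,5,6,7,8,8a-octahydronaphthalene-1-carboxylic acid | OC(=O)[C@@H]1[C@@H](C)CC=C2C(C)(C)CCC[C@]12C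
F4 | step 11 | (1R,2S,8aR)-2,5,5,8a-tetramethyl-1,2,3,5,6,7,8,8a-octahydronaphthalene-1-carbonyl chloride | ClC(=O)[C@@H]1[C@@H](C)CC=C2C(C)(C)CCC[C@]12C
F5 | step 14 | [(1R,2S,8aR)-2,5,5,8a-tetramethyl-1,2,3,5,6,7,8,8a-octahydronaphthalen-1-yl](2,3,5-trimethoxyphenyl)methanol (C11 configuration open) | COc1cc(OC)cc(C(O)[C@@H]2[C@@H](C)CC=C3C(C)(C)CCC[C@]23C)c1OC
F6 | step 14 | [(1R,2S,4aS,8aS)-2,5,5,8a-tetramethyldecahydronaphthalen-1-yl](2,3,5-trimethoxyphenyl)methanol (C11 configuration open) | COc1cc(OC)cc(C(O)[C@@H]2[C@@H](C)CC[C@H]3C(C)(C)CCC[C@]23C)c1OC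
F7 | step 14 | [(1R,2S,4aS,8aS)-2,5,5,8a-tetramethyldecahydronaphthalen-1-yl](2,3,5-trimethoxyphenyl)methanone | COc1cc(OC)cc(C(=O)[C@@H]2[C@@H](C)CC[C@H]3C(C)(C)CCC[C@]23C)c1OC
F8 | step 14 | (Z)-[(2S,4aS,8aS)-2,5,5,8a-tetramethyloctahydronaphthalen-1(2H)-ylidene](2,3,5-trimethoxyphenyl)methyl trifluoromethanesulfonate | COc1cc(OC)cc(/C(OS(=O)(=O)C(F)(F)F)=C2\[C@@H](C)CC[C@H]3C(C)(C)CCC[C@]23C)c1OC
F0 | step 12 | none | none
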